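**Retrosynthetic overview**
- The target is the reduced form of all-trans ethyl 4-(3,4-dimethoxybenzoyl)-2-(3,4,5-trimethoxyphenyl)oxolane-3-carboxylate: Felkin–Anh reduction of the aryl ketone returns the benzylic carbinol, and ester reduction returns the CH2OH group.
- Enabling feature: oxolane atoms C3 and C4 each carry an exocyclic oxygen-bearing carbon (CH2OH on C3, ArCH(OH) on C4). The C3–C4 ring bond is therefore the α,α′ bond of a latent 1,4-dicarbonyl, and both centres can be epimerized, so the 2,3-trans/3,4-trans array can settle thermodynamically from C2 alone.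
- Key disconnection: C3–C4, made by anodic oxidative coupling of an ester-derived ketene silyl acetal with an aryl ketone silyl enol ether tethered through C2–O1–C5. This closes the oxolane, the only ring built (both benzene rings are bought).
- Acyclic precursor: O1–C5 by phosphine-catalysed oxa-Michael addition of an (R)-β-hydroxy ester to an aryl vinyl ketone; C2 by asymmetric transfer hydrogenation of a commercial β-keto ester.
- Order: C2 stereocentre, ether link, bis(enol silane), oxolane ring closure, equilibration, carbinol, primary alcohol.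

Key step: step 5

Assumption: ethyl 3-oxo-3-(3,4,5-trimethoxyphenyl)propanoate and 3-chloro-1-(3,4-dimethoxyphenyl)propan-1-one are taken as purchasable building blocks.

**Step 1**
Reactants: 1 ethyl 3-oxo-3-(3,4,5-trimethoxyphenyl)propanoate
Product: 2 ethyl (3R)-3-hydroxy-3-(3,4,5-trimethoxyphenyl)propanoate
Conditions: RuCl(p-cymene)[(R,R)-TsDPEN] (1 mol %), HCO2H/Et3N (5:2), 40 °C
Reagents that add atoms: none
Why: Noyori–Ikariya asymmetric transfer hydrogenation of the aryl ketone of the β-keto ester, in which the (R,R)-ligand holds the aryl group under the η6-arene so that hydride adds to one carbonyl face and the benzylic carbinol centre should form as (R), the ester being inert.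

**Step 2**
Reactants: 3 3-chloro-1-(3,4-dimethoxyphenyl)propan-1-one
Product: 4 1-(3,4-dimethoxyphenyl)prop-2-en-1-one
Conditions: Et3N (1.5 equiv), CH2Cl2, 0 °C to rt; used fresh
Reagents that add atoms: none
Why: E1cB dehydrochlorination of the β-chloro ketone gives the aryl vinyl ketone, which is used at once because such enones oligomerize on storage, and no stereocentre is involved.

**Step 3**
Reactants: 2 ethyl (3R)-3-hydroxy-3-(3,4,5-trimethoxyphenyl)propanoate; 4 1-(3,4-dimethoxyphenyl)prop-2-en-1-one
Product: 5 ethyl (3R)-3-[3-(3,4-dimethoxyphenyl)-3-oxopropoxy]-3-(3,4,5-trimethoxyphenyl)propanoate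
Conditions: PMe3 (10 mol %), MeCN, 0 °C to rt; 4 (2 equiv) added slowly
Reagents that add atoms: none
Why: Phosphine-catalysed oxa-Michael addition (hydroalkoxylation of an enone), in which the phosphonium enolate formed from PMe3 and 4 deprotonates the carbinol and the alkoxide adds to the vinyl ketone under conditions too mild for retro-aldol cleavage or dehydration, so the (R) centre is carried through unchanged.

**Step 4**
Reactants: 5 ethyl (3R)-3-[3-(3,4-dimethoxyphenyl)-3-oxopropoxy]-3-(3,4,5-trimethoxyphenyl)propanoate
Product: 6 (3R)-1-ethoxy-3-{[3-(3,4-dimethoxyphenyl)-3-(trimethylsilyloxy)prop-2-en-1-yl]oxy}-3-(3,4,5-trimethoxyphenyl)-1-(trimethylsilyloxy)prop-1-ene (ketene silyl acetal plus silyl enol ether of 5, double-bond isomers, used crude)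
Conditions: LiN(i-Pr)2 (2.4 equiv), Me3SiCl (6 equiv, present from the start), THF, −78 °C; pentane, filtration, evaporation
Reagents that add atoms: chlorotrimethylsilane, C[Si](C)(C)Cl
Why: Kinetic double enolization with internal silyl quench (Corey conditions) turns the ketone into its silyl enol ether and the ester into its ketene silyl acetal, each lithium enolate being silylated at −78 °C faster than it can expel the β-alkoxide, so the ether link and the (R) centre should survive while double-bond geometry is irrelevant.

**Step 5**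
Reactants: 6 bis(trimethylsilyl) dienol ether described in step 4
Product: 7 ethyl (2R)-4-(3,4-dimethoxybenzoyl)-2-(3,4,5-trimethoxyphenyl)oxolane-3-carboxylate (mixture of C3/C4 epimers)
Conditions: constant-current electrolysis, undivided cell, reticulated vitreous carbon anode, Pt cathode, LiClO4 (0.1 M), 2,6-lutidine (4 equiv), MeCN/i-PrOH (4:1), 0.02 M, 2.2 F/mol, 0 °C
Reagents that add atoms: none
Why: Anodic one-electron oxidation of an enol ether π-system (both are expected to be oxidized at lower potential than the two methoxyarenes, the ketene silyl acetal first) gives a radical cation that loses its silyl group to isopropanol and becomes an ester α-radical at C3; this electrophilic radical adds to the nucleophilic β-carbon C4 of the tethered aryl silyl enol ether, and the α-siloxy benzylic radical so formed is oxidized at the anode and desilylated to the aryl ketone, so the 1,4-keto ester is unmasked as the C3–C4 bond forms (initial oxidation of the other enol ether converges on the same product). The closest known reactions are the intramolecular anodic coupling of two enol ethers to five-membered rings (Moeller-type anodic olefin coupling) and the oxidative cross-coupling of ketene silyl acetals with silyl enol ethers to γ-keto esters. The oxolane is closed in the 5-exo-trig mode across the C2–O1–C5 tether, the 6-endo alternative being disfavoured because attack at the aryl- and siloxy-bearing carbon is hindered and would leave an unstabilized radical at C4. C3 and C4 are created here under kinetic substrate control (a Beckwith–Houk chair-like transition state with the C2 aryl group pseudo-equatorial should favour 2,3-trans), but no selectivity is demanded of this step because both centres are α to a carbonyl group and are equilibrated in step 6, while C2 is not touched. What the step does need is chemoselective oxidation of the enol ethers before the arenes, secured by their lower oxidation potentials, the limited charge and the weakly nucleophilic alcohol co-solvent, and coupling within one molecule instead of between two, secured by the three-atom tether and high dilution.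

**Step 6**
Reactants: 7 ethyl (2R)-4-(3,4-dimethoxybenzoyl)-2-(3,4,5-trimethoxyphenyl)oxolane-3-carboxylate (epimer mixture)
Product: 8 ethyl (2R,3R,4R)-4-(3,4-dimethoxybenzoyl)-2-(3,4,5-trimethoxyphenyl)oxolane-3-carboxylate (2,3-trans, 3,4-trans)
Conditions: NaOEt (0.3 equiv), EtOH, rt
Reagents that add atoms: none
Why: Base-mediated epimerization through the ketone and ester enolates is under thermodynamic control, so with C2 fixed as (R) the isomer whose ester is trans to both the C2 aryl and the C4 aroyl group should dominate and C3 and C4 settle as (3R,4R), while ring opening by β-elimination is disfavoured because it is the reverse of a 5-endo-trig closure.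

**Step 7**
Reactants: 8 ethyl (2R,3R,4R)-4-(3,4-dimethoxybenzoyl)-2-(3,4,5-trimethoxyphenyl)oxolane-3-carboxylate
Product: 9 ethyl (2R,3R,4R)-4-[(S)-(3,4-dimethoxyphenyl)(hydroxy)methyl]-2-(3,4,5-trimethoxyphenyl)oxolane-3-carboxylate
Conditions: LiBH(s-Bu)3 (1.2 equiv), THF, −78 °C; then H2O
Reagents that add atoms: none
Why: Chemoselective ketone reduction by a bulky hydride under Felkin–Anh control, in which hydride attacks the aroyl carbonyl anti to the branched ring carbon C3 and past the C4 hydrogen, which should give the (S)-carbinol, while the ester is not reduced at −78 °C.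

**Step 8**
Reactants: 9 ethyl (2R,3R,4R)-4-[(S)-(3,4-dimethoxyphenyl)(hydroxy)methyl]-2-(3,4,5-trimethoxyphenyl)oxolane-3-carboxylate
Product: 10 (S)-(3,4-dimethoxyphenyl)[(3R,4S,5R)-4-(hydroxymethyl)-5-(3,4,5-trimethoxyphenyl)oxolan-3-yl]methanol
Conditions: LiAlH4 (2 equiv), THF, 0 °C; H2O, aq NaOH
Reagents that add atoms: none
Why: Hydride reduction of the ethyl ester to the primary alcohol completes the diol without touching a stereocentre, since nothing is enolized and the benzylic alkoxide cannot lactonize across the trans-substituted C3–C4 bond.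

**Compound list**
1 | ethyl 3-oxo-3-(3,4,5-trimethoxyphenyl)propanoate | CCOC(=O)CC(=O)c1cc(OC)c(OC)c(OC)c1 | starting material
2 | ethyl (3R)-3-hydroxy-3-(3,4,5-trimethoxyphenyl)propanoate | CCOC(=O)C[C@@H](O)c1cc(OC)c(OC)c(OC)c1 | intermediate
3 | 3-chloro-1-(3,4-dimethoxyphenyl)propan-1-one | ClCCC(=O)c1ccc(OC)c(OC)c1 | starting material
4 | 1-(3,4-dimethoxyphenyl)prop-2-en-1-one | C=CC(=O)c1ccc(OC)c(OC)c1 | intermediate
5 | ethyl (3R)-3-[3-(3,4-dimethoxyphenyl)-3-oxopropoxy]-3-(3,4,5-trimethoxyphenyl)propanoate | CCOC(=O)C[C@@H](OCCC(=O)c1ccc(OC)c(OC)c1)c1cc(OC)c(OC)c(OC)c1 | intermediate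
6 | (3R)-1-ethoxy-3-{[3-(3,4-dimethoxyphenyl)-3-(trimethylsilyloxy)prop-2-en-1-yl]oxy}-3-(3,4,5-trimethoxyphenyl)-1-(trimethylsilyloxy)prop-1-ene | CCOC(O[Si](C)(C)C)=C[C@@H](OCC=C(O[Si](C)(C)C)c1ccc(OC)c(OC)c1)c1cc(OC)c(OC)c(OC)c1 | intermediate
7 | ethyl (2R)-4-(3,4-dimethoxybenzoyl)-2-(3,4,5-trimethoxyphenyl)oxolane-3-carboxylate, C3/C4 epimer mixture | COc1ccc(C(=O)C2CO[C@@H](c3cc(OC)c(OC)c(OC)c3)C2C(=O)OCC)cc1OC | intermediate
8 | ethyl (2R,3R,4R)-4-(3,4-dimethoxybenzoyl)-2-(3,4,5-trimethoxyphenyl)oxolane-3-carboxylate | COc1ccc(C(=O)[C@H]2CO[C@@H](c3cc(OC)c(OC)c(OC)c3)[C@@H]2C(=O)OCC)cc1OC | intermediate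
9 | ethyl (2R,3R,4R)-4-[(S)-(3,4-dimethoxyphenyl)(hydroxy)methyl]-2-(3,4,5-trimethoxyphenyl)oxolane-3-carboxylate | COc1ccc([C@@H](O)[C@H]2CO[C@@H](c3cc(OC)c(OC)c(OC)c3)[C@@H]2C(=O)OCC)cc1OC | intermediate
10 | (S)-(3,4-dimethoxyphenyl)[(3R,4S,5R)-4-(hydroxymethyl)-5-(3,4,5-trimethoxyphenyl)oxolan-3-yl]methanol | COc1ccc([C@@H](O)[C@H]2CO[C@@H](c3cc(OC)c(OC)c(OC)c3)[C@@H]2CO)cc1OC | target

**Step count**
Total steps: 8. Longest linear sequence: 7 steps (1, 3, 4, 5, 6, 7, 8).

**Steps most likely to fail**

Step 5. The ketene silyl acetal may be solvolysed in the protic electrolyte before it is oxidized, coupling may occur between molecules instead of within one, or charge may leak into the methoxyarenes. The fallback replaces substrate oxidation by a reductively initiated radical–polar crossover. Setting out from 6, N-iodosuccinimide (1.05 equiv, THF, −78 °C) should iodinate only the far more nucleophilic ketene silyl acetal and give ethyl (3S)-3-{[3-(3,4-dimethoxyphenyl)-3-(trimethylsilyloxy)prop-2-en-1-yl]oxy}-2-iodo-3-(3,4,5-trimethoxyphenyl)propanoate F1 (same spatial arrangement at the benzylic carbon; the descriptor changes by priority only). Irradiation with blue light in MeCN with fac-Ir(ppy)3 (1 mol %) and 2,6-lutidine should reduce the C–I bond and let the ester α-radical close the oxolane 5-exo onto the silyl enol ether. The α-siloxy benzylic radical is then oxidized by the tetravalent iridium formed in the first electron transfer, and loss of the silyl group brings the route back at 7.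

Step 4. β-Elimination of the alkoxide from the ester or ketone enolate, or an intramolecular aldol or Claisen reaction, may outrun silylation. The fallback installs the radical precursor while the β-oxygen is still an alkoxide that cannot leave, and afterwards uses only soft enolization. Setting out from 2, the dianion (LiN(i-Pr)2, 2.2 equiv, THF, −78 to −40 °C) is selenenylated with PhSeBr to ethyl (3S)-3-hydroxy-2-(phenylselanyl)-3-(3,4,5-trimethoxyphenyl)propanoate F2. PMe3-catalysed oxa-Michael addition to 4, as in step 3, gives ethyl (3S)-3-[3-(3,4-dimethoxyphenyl)-3-oxopropoxy]-2-(phenylselanyl)-3-(3,4,5-trimethoxyphenyl)propanoate F3. Me3SiOTf and Et3N (CH2Cl2, 0 °C) convert only the ketone into its silyl enol ether, ethyl (3S)-3-{[3-(3,4-dimethoxyphenyl)-3-(trimethylsilyloxy)prop-2-en-1-yl]oxy}-2-(phenylselanyl)-3-(3,4,5-trimethoxyphenyl)propanoate F4. Photolysis in benzene with a little (Bu3Sn)2 then starts a phenylselanyl group-transfer radical cyclization (C–Se homolysis, 5-exo addition of the C3 radical to C4, selenium transfer to the α-siloxy radical, collapse to the ketone), which brings the route back at 7.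

Step 7. Facial selectivity of hydride delivery may be poor if the two ring carbons flanking C4 do not differ enough in size. The fallback corrects the carbinol centre by inversion instead of relying on substrate control. Setting out from 8, unselective reduction (NaBH4, CeCl3, EtOH, −20 °C) and separation give, beside 9, the epimer ethyl (2R,3R,4R)-4-[(R)-(3,4-dimethoxyphenyl)(hydroxy)methyl]-2-(3,4,5-trimethoxyphenyl)oxolane-3-carboxylate F5. Mitsunobu esterification (4-nitrobenzoic acid, PPh3, diisopropyl azodicarboxylate, toluene, 0 °C) inverts it to ethyl (2R,3R,4R)-4-[(S)-(3,4-dimethoxyphenyl)(4-nitrobenzoyloxy)methyl]-2-(3,4,5-trimethoxyphenyl)oxolane-3-carboxylate F6. Ethanolysis (K2CO3, EtOH, rt) brings the route back at 9.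

**Further compounds**
F1 | step 5 | ethyl (3S)-3-{[3-(3,4-dimethoxyphenyl)-3-(trimethylsilyloxy)prop-2-en-1-yl]oxy}-2-iodo-3-(3,4,5-trimethoxyphenyl)propanoate | CCOC(=O)C(I)[C@@H](OCC=C(O[Si](C)(C)C)c1ccc(OC)c(OC)c1)c1cc(OC)c(OC)c(OC)c1
F2 | step 4 | ethyl (3S)-3-hydroxy-2-(phenylselanyl)-3-(3,4,5-trimethoxyphenyl)propanoate | CCOC(=O)C([Se]c1ccccc1)[C@@H](O)c1cc(OC)c(OC)c(OC)c1
F3 | step 4 | ethyl (3S)-3-[3-(3,4-dimethoxyphenyl)-3-oxopropoxy]-2-(phenylselanyl)-3-(3,4,5-trimethoxyphenyl)propanoate | CCOC(=O)C([Se]c1ccccc1)[C@@H](OCCC(=O)c1ccc(OC)c(OC)c1)c1cc(OC)c(OC)c(OC)c1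
F4 | step 4 | ethyl (3S)-3-{[3-(3,4-dimethoxyphenyl)-3-(trimethylsilyloxy)prop-2-en-1-yl]oxy}-2-(phenylselanyl)-3-(3,4,5-trimethoxyphenyl)propanoate | CCOC(=O)C([Se]c1ccccc1)[C@@H](OCC=C(O[Si](C)(C)C)c1ccc(OC)c(OC)c1)c1cc(OC)c(OC)c(OC)c1
F5 | step 7 | ethyl (2R,3R,4R)-4-[(R)-(3,4-dimethoxyphenyl)(hydroxy)methyl]-2-(3,4,5-trimethoxyphenyl)oxolane-3-carboxylate | COc1ccc([C@H](O)[C@H]2CO[C@@H](c3cc(OC)c(OC)c(OC)c3)[C@@H]2C(=O)OCC)cc1OC
F6 | step 7 | ethyl (2R,3R,4R)-4-[(S)-(3,4-dimethoxyphenyl)(4-nitrobenzoyloxy)methyl]-2-(3,4,5-trimethoxyphenyl)oxolane-3-carboxylate | COc1ccc([C@@H](OC(=O)c4ccc(cc4)[N+](=O)[O-])[C@H]2CO[C@@H](c3cc(OC)c(OC)c(OC)c3)[C@@H]2C(=O)OCC)cc1OC
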